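**Plan**
1. Retrosynthetic cuts: the two indole N–S bonds and the imidazole N1–CH2Ar bond are protecting-group bonds and go first. The skeletal cuts are C4–C5 and C2–N3 of the imidazole, then the amide bond between the future C2 carbon and N1.
2. Enabling feature: in the central 1,3-diazole ring these two bonds do not touch. Removing them leaves a three-atom piece C2–N1–C5 (C2 bears one 6-bromoindol-3-yl, C5 only H) and a two-atom piece N3=C4 (C4 bears the other indolyl). These are a C–N–C azomethine-ylide dipole and a C=N dipolarophile.
3. The dipole is the münchnone of an N-aroyl-N-(2,4-dimethoxybenzyl)glycine and the dipolarophile is an N-tosyl aldimine. CO2 and toluenesulfinate leave tracelessly and set the aromatic oxidation level.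
4. Forward: both bromoindole units come from one purchased aldehyde. After N-tosylation it diverges to the acid chloride (steps 2–3) and the imine (step 6), and glycine is benzylated and acylated (steps 4–5). The imidazole, the only ring built, closes in step 7, and DMB and then the tosyl groups are removed (steps 8–9).
5. Stereochemistry: the target is flat and achiral, so nothing has to be set. The sp3 centres that appear transiently in step 7 vanish on aromatisation.

Key step: step 7

Remark on the chemistry: nortopsentin A has no stereogenic element, so the given structure is its only stereoisomer. The N1–H and N3–H tautomers of the free imidazole are one compound.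

**Step 1**
Reactants: 1 6-bromo-1H-indole-3-carbaldehyde
Product: 2 6-bromo-1-tosylindole-3-carbaldehyde
Conditions: TsCl, Et3N, cat. DMAP, CH2Cl2, 0 °C → rt
Reagents that add atoms: p-toluenesulfonyl chloride, Cc1ccc(cc1)S(=O)(=O)Cl
Why: DMAP-catalysed N-sulfonylation is routine for 3-formylindoles, whose N–H is acidified by the vinylogous formamide, and the tosyl group then lowers indole nucleophilicity and raises the electrophilicity of the C3 carbonyl carbon.

**Step 2**
Reactants: 2 6-bromo-1-tosylindole-3-carbaldehyde
Product: 3 6-bromo-1-tosylindole-3-carboxylic acid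
Conditions: NaClO2, NaH2PO4, 2-methyl-2-butene, t-BuOH–THF–H2O, rt
Reagents that add atoms: sodium chlorite, [Na+].[O-]Cl=O
Why: The Pinnick oxidation converts aryl aldehydes to acids in a buffered medium that spares the N–S and C–Br bonds, and the alkene traps hypochlorous acid before it can chlorinate a ring.

**Step 3**
Reactants: 3 6-bromo-1-tosylindole-3-carboxylic acid
Product: 4 6-bromo-1-tosylindole-3-carbonyl chloride
Conditions: (COCl)2, cat. DMF, CH2Cl2, 0 °C → rt; evaporated and used crude
Reagents that add atoms: oxalyl chloride, O=C(Cl)C(=O)Cl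
Why: Vilsmeier-type activation with oxalyl chloride and catalytic DMF is the standard acid chloride synthesis, gives only volatile by-products, and touches neither the sulfonamide nor the bromide.

**Step 4**
Reactants: 5 glycine; 6 2,4-dimethoxybenzaldehyde
Product: 8 N-(2,4-dimethoxybenzyl)glycine, via sodium N-(2,4-dimethoxybenzylidene)glycinate 7 (not isolated)
Conditions: NaOH (1 equiv), H2O–MeOH, rt; NaBH4, 0 °C; HCl to pH 6
Reagents that add atoms: none
Why: In this reductive alkylation of an amino acid salt one equivalent of aldehyde is fully bound as the aldimine before borohydride is added, which should hold the reaction at monoalkylation, and the zwitterion should precipitate near its isoelectric point.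

**Step 5**
Reactants: 8 N-(2,4-dimethoxybenzyl)glycine; 4 6-bromo-1-tosylindole-3-carbonyl chloride
Product: 11 N-(2,4-dimethoxybenzyl)-N-[(6-bromo-1-tosylindol-3-yl)carbonyl]glycine, via trimethylsilyl N-(2,4-dimethoxybenzyl)glycinate 9 (not isolated), via trimethylsilyl ester of the acylated glycine 10 (not isolated)
Conditions: 8 (slight excess), TMSCl, iPr2NEt, CH2Cl2, reflux; 4, 0 °C → rt; aq. citric acid
Reagents that add atoms: none
Why: In this N-acylation under transient silyl-ester protection the zwitterion dissolves with its secondary amine free for the acid chloride, and the silyl ester is lost in the mild aqueous work-up, so neither strong acid (a threat to the N-DMB amide) nor hydroxide (a threat to the N-tosyl group) is needed to free the carboxyl group.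

**Step 6**
Reactants: 2 6-bromo-1-tosylindole-3-carbaldehyde
Product: 12 (E)-N-[(6-bromo-1-tosylindol-3-yl)methylidene]-4-methylbenzenesulfonamide
Conditions: TsNH2, Ti(OEt)4, CH2Cl2, reflux; brine, Celite filtration, crystallisation
Reagents that add atoms: p-toluenesulfonamide, Cc1ccc(cc1)S(N)(=O)=O
Why: Lewis-acid-mediated dehydrative condensation of an aryl aldehyde with a primary sulfonamide, with the titanium alkoxide activating the carbonyl and binding the water, is a standard route to N-sulfonyl aldimines and gives the less crowded E isomer.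

**Step 7**
Reactants: 11 N-(2,4-dimethoxybenzyl)-N-[(6-bromo-1-tosylindol-3-yl)carbonyl]glycine; 12 (E)-N-[(6-bromo-1-tosylindol-3-yl)methylidene]-4-methylbenzenesulfonamide
Product: 16 1-(2,4-dimethoxybenzyl)-2,4-bis(6-bromo-1-tosylindol-3-yl)imidazole, via münchnone 13 (not isolated), via bicyclic lactone cycloadduct 14 (not isolated), via cyclic azomethine ylide 15 (not isolated)
Conditions: 12 (1.5 equiv), iPr2NEt (1.2 equiv), 4 Å MS, CH2Cl2, rt; DIC (1.5 equiv) by syringe pump; then 40 °C
Reagents that add atoms: none
Why: The carbodiimide cyclodehydrates 11 to the mesoionic 1,3-oxazolium-5-olate 13, a masked azomethine ylide whose termini are the aroyl-derived carbon and the glycine CH. The glycine carbon adds to the imine carbon of 12 (imidazole C5–C4 bond) and the sulfonamide nitrogen adds to the aroyl-derived carbon (imidazole N3–C2 bond) to give bicyclic lactone 14, which expels CO2 by cycloreversion to ylide 15, and loss of toluenesulfinate from N3 followed by loss of the C4 proton aromatises 15 to 16. The closest known reaction type is this very one, the formal 1,3-dipolar cycloaddition of carbodiimide-generated münchnones with N-sulfonyl aldimines that ends in imidazoles. The imidazole is the only ring kept and it closes in a [3+2] mode, three atoms (C2, N1, C5) coming from the dipole and two (N3, C4) from the imine, either concertedly and asynchronously or as a Mannich-type addition followed by N-to-C2 closure. No stereocentre is retained, since the sp3 centres of 14 and 15 arise as racemates and are erased on aromatisation. The step needs regioselectivity (2,4- instead of 4,5-diindolyl pattern) and cross-reaction over self-reaction of the C–H münchnone: the first rests on the polarity match between the unhindered, most nucleophilic glycine carbon and the electrophilic imine carbon, reinforced by the bulky indolyl group shielding the other terminus, and the second on slow carbodiimide addition into an excess of 12, with the electron-withdrawing N-tosyl groups suppressing indole nucleophilicity and iPr2NEt holding the released sulfinic acid as a salt so that it cannot add to 12.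

**Step 8**
Reactants: 16 1-(2,4-dimethoxybenzyl)-2,4-bis(6-bromo-1-tosylindol-3-yl)imidazole
Product: 17 2,4-bis(6-bromo-1-tosylindol-3-yl)-1H-imidazole
Conditions: TFA, anisole (excess), 60 °C; aq. NaHCO3
Reagents that add atoms: none
Why: In this SN1 acidolysis of an electron-rich N-benzyl group the protonated imidazole leaves and anisole captures the dimethoxybenzyl cation by Friedel–Crafts alkylation, while the N-tosylindoles are stable to TFA and too electron-poor to be benzylated, which is why this step precedes detosylation.

**Step 9**
Reactants: 17 2,4-bis(6-bromo-1-tosylindol-3-yl)-1H-imidazole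
Product: 18 nortopsentin A, 2,4-bis(6-bromo-1H-indol-3-yl)-1H-imidazole
Conditions: KOH (excess), cat. cetyltrimethylammonium bromide, THF–H2O, 65 °C; 1 M HCl to pH 7
Reagents that add atoms: none
Why: Phase-transfer-catalysed N-desulfonylation by hydroxide attack at sulfur releases the stabilised indolide, leaves aryl bromides untouched where dissolving-metal desulfonylation may not, and, being alcohol-free, forms no alkyl tosylate that could alkylate the imidazole.

**Compound list**
1 | 6-bromo-1H-indole-3-carbaldehyde | O=Cc1c[nH]c2cc(Br)ccc12 | starting material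
2 | 6-bromo-1-tosylindole-3-carbaldehyde | O=Cc1cn(S(=O)(=O)c2ccc(C)cc2)c2cc(Br)ccc12 | intermediate
3 | 6-bromo-1-tosylindole-3-carboxylic acid | OC(=O)c1cn(S(=O)(=O)c2ccc(C)cc2)c2cc(Br)ccc12 | intermediate
4 | 6-bromo-1-tosylindole-3-carbonyl chloride | ClC(=O)c1cn(S(=O)(=O)c2ccc(C)cc2)c2cc(Br)ccc12 | intermediate
5 | glycine | NCC(=O)O | starting material
6 | 2,4-dimethoxybenzaldehyde | COc1ccc(C=O)c(OC)c1 | starting material
7 | sodium (E)-N-(2,4-dimethoxybenzylidene)glycinate | COc1ccc(/C=N/CC(=O)[O-])c(OC)c1.[Na+] | intermediate
8 | N-(2,4-dimethoxybenzyl)glycine | COc1ccc(CNCC(=O)O)c(OC)c1 | intermediate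
9 | trimethylsilyl N-(2,4-dimethoxybenzyl)glycinate | COc1ccc(CNCC(=O)O[Si](C)(C)C)c(OC)c1 | intermediate
10 | trimethylsilyl N-(2,4-dimethoxybenzyl)-N-[(6-bromo-1-tosylindol-3-yl)carbonyl]glycinate | COc1ccc(CN(CC(=O)O[Si](C)(C)C)C(=O)c2cn(S(=O)(=O)c3ccc(C)cc3)c3cc(Br)ccc23)c(OC)c1 | intermediate
11 | N-(2,4-dimethoxybenzyl)-N-[(6-bromo-1-tosylindol-3-yl)carbonyl]glycine | OC(=O)CN(Cc1ccc(OC)cc1OC)C(=O)c1cn(S(=O)(=O)c2ccc(C)cc2)c2cc(Br)ccc12 | intermediate
12 | (E)-N-[(6-bromo-1-tosylindol-3-yl)methylidene]-4-methylbenzenesulfonamide | Cc1ccc(cc1)S(=O)(=O)/N=C/c1cn(S(=O)(=O)c2ccc(C)cc2)c2cc(Br)ccc12 | intermediate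
13 | 2-(6-bromo-1-tosylindol-3-yl)-3-(2,4-dimethoxybenzyl)-1,3-oxazol-3-ium-5-olate (münchnone) | [O-]C1=C[N+](Cc2ccc(OC)cc2OC)=C(c2cn(S(=O)(=O)c3ccc(C)cc3)c3cc(Br)ccc23)O1 | intermediate
14 | 1,5-bis(6-bromo-1-tosylindol-3-yl)-7-(2,4-dimethoxybenzyl)-6-tosyl-2-oxa-6,7-diazabicyclo[2.2.1]heptan-3-one (racemic, configuration at C5 open, all centres lost later) | O=C1OC2(c3cn(S(=O)(=O)c4ccc(C)cc4)c4cc(Br)ccc34)N(S(=O)(=O)c3ccc(C)cc3)C(c3cn(S(=O)(=O)c4ccc(C)cc4)c4cc(Br)ccc34)C1N2Cc1ccc(OC)cc1OC | intermediate
15 | 2,4-bis(6-bromo-1-tosylindol-3-yl)-1-(2,4-dimethoxybenzyl)-3-tosyl-3,4-dihydroimidazol-1-ium-5-ide (racemic cyclic azomethine ylide) | COc1ccc(C[N+]2=C(c3cn(S(=O)(=O)c4ccc(C)cc4)c4cc(Br)ccc34)N(S(=O)(=O)c3ccc(C)cc3)C(c3cn(S(=O)(=O)c4ccc(C)cc4)c4cc(Br)ccc34)[CH-]2)c(OC)c1 | intermediate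
16 | 1-(2,4-dimethoxybenzyl)-2,4-bis(6-bromo-1-tosylindol-3-yl)imidazole | COc1ccc(Cn2cc(-c3cn(S(=O)(=O)c4ccc(C)cc4)c4cc(Br)ccc34)nc2-c2cn(S(=O)(=O)c3ccc(C)cc3)c3cc(Br)ccc23)c(OC)c1 | intermediate
17 | 2,4-bis(6-bromo-1-tosylindol-3-yl)-1H-imidazole | Cc1ccc(cc1)S(=O)(=O)n1cc(-c2c[nH]c(-c3cn(S(=O)(=O)c4ccc(C)cc4)c4cc(Br)ccc34)n2)c2ccc(Br)cc12 | intermediate
18 | nortopsentin A, 2,4-bis(6-bromo-1H-indol-3-yl)-1H-imidazole (achiral) | Brc1ccc2c(-c3c[nH]c(-c4c[nH]c5cc(Br)ccc45)n3)c[nH]c2c1 | target

**Step count**
Total step count: 9.
Longest linear sequence: 7 (steps 1, 2, 3, 5, 7, 8, 9).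

**Steps most likely to fail**

First, step 7. The münchnone has no substituent on its glycine carbon. It may acylate itself or oligomerise faster than it meets the only moderately electrophilic heteroaryl imine, and the activated acid may drift to an N-acylurea. The fallback gives up the dipole for a Davidson-type imidazole synthesis. It sets out from 4 and 3 and returns at 17.
- Acid chloride 4 with ethereal diazomethane at 0 °C should give 1-(6-bromo-1-tosylindol-3-yl)-2-diazoethanone F1.
- Aqueous HBr in Et2O converts this into 2-bromo-1-(6-bromo-1-tosylindol-3-yl)ethanone F2.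
- The potassium salt of acid 3 (K2CO3, DMF, rt) displaces the bromide to give 2-(6-bromo-1-tosylindol-3-yl)-2-oxoethyl 6-bromo-1-tosylindole-3-carboxylate F3.
- Heating F3 with a large excess of NH4OAc in AcOH condenses it with two molecules of ammonia to 17. The ester acyl carbon becomes C2 and the ketone carbon becomes C4.
- Steps 4–6 and 8 then become unnecessary, and step 9 completes the synthesis.

Second, step 6. The formyl group retains some vinylogous-amide character, so condensation may stall. The imine may also hydrolyse while the titanium residues are removed. The fallback stores the imine as a crystalline sulfinate adduct. It sets out from 2 and returns at 12.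
- Aldehyde 2, TsNH2 and sodium p-toluenesulfinate in HCOOH–H2O at rt should precipitate N-[(6-bromo-1-tosylindol-3-yl)(tosyl)methyl]-4-methylbenzenesulfonamide F4 (racemic), which drives the equilibrium.
- Shaking F4 in CH2Cl2 with aqueous NaHCO3 eliminates sulfinate and releases 12 just before use.

Third, step 8. Heterolysis of the N–benzyl bond may be slow, and the benzyl cation may re-attach at imidazole C5 or nitrogen before anisole captures it. The fallback replaces cation chemistry by oxidative debenzylation. It sets out from 16 and returns at 17.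
- Ceric ammonium nitrate in MeCN–H2O at 0 °C oxidises the dimethoxyarene, the most electron-rich ring present, by single-electron transfer.
- Water adds at the benzylic carbon, and the hemiaminal collapses to 17 and an aldehyde, so no alkylating species is formed.
- This fallback makes no compound outside the list (F0).

**Further compounds**
F1 | step 7 | 1-(6-bromo-1-tosylindol-3-yl)-2-diazoethanone | [N-]=[N+]=CC(=O)c1cn(S(=O)(=O)c2ccc(C)cc2)c2cc(Br)ccc12
F2 | step 7 | 2-bromo-1-(6-bromo-1-tosylindol-3-yl)ethanone | BrCC(=O)c1cn(S(=O)(=O)c2ccc(C)cc2)c2cc(Br)ccc12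
F3 | step 7 | 2-(6-bromo-1-tosylindol-3-yl)-2-oxoethyl 6-bromo-1-tosylindole-3-carboxylate | O=C(COC(=O)c1cn(S(=O)(=O)c2ccc(C)cc2)c2cc(Br)ccc12)c1cn(S(=O)(=O)c2ccc(C)cc2)c2cc(Br)ccc12
F4 | step 6 | N-[(6-bromo-1-tosylindol-3-yl)(tosyl)methyl]-4-methylbenzenesulfonamide (racemic) | Cc1ccc(cc1)S(=O)(=O)NC(c1cn(S(=O)(=O)c2ccc(C)cc2)c2cc(Br)ccc12)S(=O)(=O)c1ccc(C)cc1
F0 | step 8 | none | none
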